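Everything rests on disconnecting the C2–C3 bond of ring C: the flavanone is unfolded to an aryl diazomethyl ketone in which the ring A oxygen O1 carries ring B as a plain benzyl ether. A chiral dirhodium carboxylate converts the diazo carbon (future C3) into a carbenoid that inserts into one diastereotopic C2–H bond, closing the pyranone ring and setting C2 in a single operation. The step exploits that C2 is benzylic to the electron-rich ring B, α to O1, and 1,6 to C3 across C4, C4a, C8a and O1. The precursor comes from phloroacetophenone by Mitsunobu benzylation, ortho-iodination and Negishi coupling with an Evans-derived (R)-lavandulyl zinc reagent.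

Key step: step 13

Remark on numbering: flavanone numbering is used for the ring atoms (O1, C2, C3, C4, C4a, C5 to C8, C8a; ring A is the benzo ring, ring B the 2-aryl group, ring C the pyranone). The target is the (2S)-flavanone carrying the (2S)-5-methyl-2-(prop-1-en-2-yl)hex-4-en-1-yl side chain at C6, which corresponds spatially to (R)-lavandulol.

Assumption: one enantiomer of Rh2(BSP)4 is taken to deliver the 2S configuration in step 13. The first run settles the choice between the two mirror-image catalysts (from L- or D-proline).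

Step 1
Reactants: 1 (R)-4-benzyl-1,3-oxazolidin-2-one; 2 3-methylbut-2-enoyl chloride
Product: 3 (4R)-4-benzyl-3-(3-methylbut-2-enoyl)-1,3-oxazolidin-2-one
Conditions: n-BuLi, THF, −78 °C; then 2, −78 → 0 °C
Reagents that add atoms: none
Why: N-acylation of the lithiated oxazolidinone by the acid chloride is a standard imide formation, and the low temperature avoids vinylketene formation from 2.

Step 2
Reactants: 3 (4R)-4-benzyl-3-(3-methylbut-2-enoyl)-1,3-oxazolidin-2-one; 4 1-bromo-3-methylbut-2-ene (prenyl bromide)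
Product: 6 (4R)-4-benzyl-3-[(2R)-5-methyl-2-(prop-1-en-2-yl)hex-4-enoyl]-1,3-oxazolidin-2-one, via sodium dienolate 5 (not isolated)
Conditions: NaN(SiMe3)2, THF, −78 °C; then 4, −78 → −40 °C
Reagents that add atoms: none
Why: Evans asymmetric alkylation in its deconjugative form, in which γ-deprotonation gives the chelated Z-dienolate 5 that should be alkylated at the α-carbon on the face opposite the benzyl group of the (R)-auxiliary, setting the 2R centre.

Step 3
Reactants: 6 (4R)-4-benzyl-3-[(2R)-5-methyl-2-(prop-1-en-2-yl)hex-4-enoyl]-1,3-oxazolidin-2-one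
Product: 7 (R)-lavandulol, (2R)-5-methyl-2-(prop-1-en-2-yl)hex-4-en-1-ol
Conditions: LiBH4, H2O (1 equiv), Et2O, 0 °C
Reagents that add atoms: none
Why: Reductive cleavage of the N-acyl oxazolidinone by LiBH4 should give the primary alcohol without touching the β,γ-alkene or the α-centre, and returns auxiliary 1.

Step 4
Reactants: 7 (R)-lavandulol
Product: 8 (R)-lavandulyl iodide, (3R)-3-(iodomethyl)-2,6-dimethylhepta-1,5-diene
Conditions: I2, PPh3, imidazole, CH2Cl2, 0 °C
Reagents that add atoms: iodine, II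
Why: Appel-type iodination of a primary alcohol under neutral conditions, with the stereocentre β to the reacting carbon and therefore untouched.

Step 5
Reactants: 9 4-hydroxy-2-methoxybenzaldehyde
Product: 10 2-methoxy-4-[(triisopropylsilyl)oxy]benzaldehyde
Conditions: i-Pr3SiCl, imidazole, DMF, rt
Reagents that add atoms: chlorotriisopropylsilane, CC(C)[Si](Cl)(C(C)C)C(C)C
Why: Silylation of the only hydroxyl group gives a hindered aryl silyl ether that should survive the later basic and organometallic steps (phenol protection).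

Step 6
Reactants: 10 2-methoxy-4-[(triisopropylsilyl)oxy]benzaldehyde
Product: 11 {2-methoxy-4-[(triisopropylsilyl)oxy]phenyl}methanol
Conditions: NaBH4, MeOH, 0 °C
Reagents that add atoms: none
Why: Chemoselective borohydride reduction of the aldehyde to the benzylic alcohol leaves the hindered aryl silyl ether intact.

Step 7
Reactants: 12 1-(2,4,6-trihydroxyphenyl)ethan-1-one (phloroacetophenone)
Product: 13 1-{2,6-dihydroxy-4-[(triisopropylsilyl)oxy]phenyl}ethan-1-one
Conditions: i-Pr3SiCl (1.05 equiv), imidazole, DMF, 0 °C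
Reagents that add atoms: chlorotriisopropylsilane, CC(C)[Si](Cl)(C(C)C)C(C)C
Why: Selective silylation of the most acidic, unhindered para hydroxyl, while the two hydroxyls flanking the acetyl group are hydrogen-bonded and shielded (regioselective phenol protection).

Step 8
Reactants: 13 1-{2,6-dihydroxy-4-[(triisopropylsilyl)oxy]phenyl}ethan-1-one; 11 {2-methoxy-4-[(triisopropylsilyl)oxy]phenyl}methanol
Product: 14 1-[2-hydroxy-6-({2-methoxy-4-[(triisopropylsilyl)oxy]phenyl}methoxy)-4-[(triisopropylsilyl)oxy]phenyl]ethan-1-one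
Conditions: PPh3, DIAD, THF, 0 °C → rt
Reagents that add atoms: none
Why: Mitsunobu etherification alkylates one of the two equivalent phenols of symmetric 13 with the primary benzylic alcohol, and the remaining hydroxyl stays locked in a hydrogen bond to the acetyl group and should resist a second alkylation.

Step 9
Reactants: 14 1-[2-hydroxy-6-({2-methoxy-4-[(triisopropylsilyl)oxy]phenyl}methoxy)-4-[(triisopropylsilyl)oxy]phenyl]ethan-1-one
Product: 15 1-[2-hydroxy-3-iodo-6-({2-methoxy-4-[(triisopropylsilyl)oxy]phenyl}methoxy)-4-[(triisopropylsilyl)oxy]phenyl]ethan-1-one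
Conditions: BnMe3N ICl2, CaCO3, CH2Cl2–MeOH, rt
Reagents that add atoms: benzyltrimethylammonium dichloroiodate, C[N+](C)(C)Cc1ccccc1.Cl[I-]Cl
Why: Electrophilic aromatic iodination of the phenol ring should go to the position ortho to the free chelated hydroxyl (between OH and the silyloxy group, the sterically more open vacant site), while the ether-only ring B is much less reactive toward this mild iodonium source.

Step 10
Reactants: 15 1-[2-hydroxy-3-iodo-6-({2-methoxy-4-[(triisopropylsilyl)oxy]phenyl}methoxy)-4-[(triisopropylsilyl)oxy]phenyl]ethan-1-one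
Product: 16 1-{2-[(tert-butyldimethylsilyl)oxy]-3-iodo-6-({2-methoxy-4-[(triisopropylsilyl)oxy]phenyl}methoxy)-4-[(triisopropylsilyl)oxy]phenyl}ethan-1-one
Conditions: t-BuMe2SiCl, imidazole, DMAP (cat.), DMF, 40 °C
Reagents that add atoms: tert-butylchlorodimethylsilane, CC(C)(C)[Si](C)(C)Cl
Why: Silylation caps the future O5 with a group that has no C–H bond α to oxygen, as step 13 requires, and removes the acidic proton before the organozinc coupling (phenol protection).

Step 11
Reactants: 16 1-{2-[(tert-butyldimethylsilyl)oxy]-3-iodo-6-({2-methoxy-4-[(triisopropylsilyl)oxy]phenyl}methoxy)-4-[(triisopropylsilyl)oxy]phenyl}ethan-1-one; 8 (R)-lavandulyl iodide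
Product: 19 1-{2-[(tert-butyldimethylsilyl)oxy]-6-({2-methoxy-4-[(triisopropylsilyl)oxy]phenyl}methoxy)-3-[(2S)-5-methyl-2-(prop-1-en-2-yl)hex-4-en-1-yl]-4-[(triisopropylsilyl)oxy]phenyl}ethan-1-one, via (R)-lavandulyllithium 17 (not isolated), via (R)-lavandulylzinc chloride 18 (not isolated)
Conditions: 8, t-BuLi (2.1 equiv), Et2O, −78 °C; ZnCl2, THF, −78 °C → rt; then 16, Pd(OAc)2 (5 mol%), SPhos (10 mol%), THF–NMP, 50 °C
Reagents that add atoms: none
Why: Negishi sp2–sp3 coupling, in which iodine–lithium exchange and transmetalation to zinc avoid radical intermediates that could rearrange the homoallyl unit, and the bulky biarylphosphine should drive oxidative addition and fast reductive elimination at the hindered iodide so that the β-stereocentre is carried over unchanged.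

Step 12
Reactants: 19 1-{2-[(tert-butyldimethylsilyl)oxy]-6-({2-methoxy-4-[(triisopropylsilyl)oxy]phenyl}methoxy)-3-[(2S)-5-methyl-2-(prop-1-en-2-yl)hex-4-en-1-yl]-4-[(triisopropylsilyl)oxy]phenyl}ethan-1-one
Product: 21 2-diazo-1-{2-[(tert-butyldimethylsilyl)oxy]-6-({2-methoxy-4-[(triisopropylsilyl)oxy]phenyl}methoxy)-3-[(2S)-5-methyl-2-(prop-1-en-2-yl)hex-4-en-1-yl]-4-[(triisopropylsilyl)oxy]phenyl}ethan-1-one, via trifluoroacetyl diketone 20 (not isolated)
Conditions: LiN(SiMe3)2, THF, −78 °C; CF3CO2CH2CF3, −78 °C; then MeSO2N3, Et3N, H2O (1 equiv), MeCN, rt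
Reagents that add atoms: methanesulfonyl azide, CS(=O)(=O)N=[N+]=[N-]
Why: Detrifluoroacetylative Regitz-type diazo transfer, in which the kinetic lithium enolate is trifluoroacetylated to the activated 1,3-diketone 20, which should accept the diazo group from the sulfonyl azide and lose the trifluoroacetyl group as the sulfonamide.

Step 13
Reactants: 21 2-diazo-1-{2-[(tert-butyldimethylsilyl)oxy]-6-({2-methoxy-4-[(triisopropylsilyl)oxy]phenyl}methoxy)-3-[(2S)-5-methyl-2-(prop-1-en-2-yl)hex-4-en-1-yl]-4-[(triisopropylsilyl)oxy]phenyl}ethan-1-one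
Product: 22 (2S)-5-[(tert-butyldimethylsilyl)oxy]-2-{2-methoxy-4-[(triisopropylsilyl)oxy]phenyl}-6-[(2S)-5-methyl-2-(prop-1-en-2-yl)hex-4-en-1-yl]-7-[(triisopropylsilyl)oxy]-2,3-dihydro-4H-chromen-4-one
Conditions: Rh2(BSP)4 [dirhodium tetrakis(N-benzenesulfonylprolinate)] (2 mol%, the enantiomer that gives (2S)-22), 4 Å sieves, CH2Cl2, 0 °C → rt, slow addition of 21 at high dilution
Reagents that add atoms: none
Why: The divalent rhodium carboxylate should decompose the diazoketone with loss of N2 to an electrophilic rhodium carbenoid at the future C3, which inserts into the benzylic ether C–H bond at the future C2 through a concerted, asynchronous three-centre transition state with hydride-transfer character (intramolecular carbenoid C–H insertion). The closest known reaction type is the dirhodium carboxylate-catalysed cyclization of 2-alkoxyaryl diazoketones to 2-substituted chroman-4-ones, which includes benzyl ethers and chiral prolinate catalysts. Ring C is closed in a 1,6-insertion mode through a six-membered cyclic transition state made of C3, C4, C4a, C8a, O1 and C2, and no 1,5-site exists because that position is O1 itself. The new stereocentre C2 is set by the chiral carboxylate ligands of the catalyst, which discriminate the two diastereotopic benzylic hydrogens, while the remote lavandulyl centre should exert no influence. The step needs chemoselectivity for this C–H bond over oxonium ylide formation at O1 with [1,2]-benzyl shift, over insertion on the O5 side and over cyclopropanation of the lavandulyl alkenes: the C2–H bond is doubly activated by O1 and by the 2-methoxy-4-silyloxyphenyl ring, the O5 group is a silyl ether with no C–H bond α to oxygen, the aryl ether oxygen is a poor ylide donor toward a carboxylate-ligated carbenoid, and the alkenes cannot reach C3 through a small ring. Slow addition at high dilution should suppress intermolecular cyclopropanation and carbene dimerization.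

Step 14
Reactants: 22 (2S)-5-[(tert-butyldimethylsilyl)oxy]-2-{2-methoxy-4-[(triisopropylsilyl)oxy]phenyl}-6-[(2S)-5-methyl-2-(prop-1-en-2-yl)hex-4-en-1-yl]-7-[(triisopropylsilyl)oxy]-2,3-dihydro-4H-chromen-4-one
Product: 23 (2S)-5,7-dihydroxy-2-(4-hydroxy-2-methoxyphenyl)-6-[(2S)-5-methyl-2-(prop-1-en-2-yl)hex-4-en-1-yl]-2,3-dihydro-4H-chromen-4-one (target)
Conditions: Bu4NF, AcOH (1:1), THF, 0 °C
Reagents that add atoms: none
Why: Fluoride-mediated cleavage of the three aryl silyl ethers under acetic acid buffering should free the phenols without the acid that would cyclize the lavandulyl group onto O5 or O7 and without the free phenoxide that would open ring C and epimerize C2 (global desilylation).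

Compound list

1 | (R)-4-benzyl-1,3-oxazolidin-2-one | O=C1N[C@H](Cc2ccccc2)CO1 | starting material
2 | 3-methylbut-2-enoyl chloride | CC(C)=CC(=O)Cl | starting material
3 | (4R)-4-benzyl-3-(3-methylbut-2-enoyl)-1,3-oxazolidin-2-one | CC(C)=CC(=O)N1C(=O)OC[C@H]1Cc1ccccc1 | intermediate
4 | 1-bromo-3-methylbut-2-ene (prenyl bromide) | CC(C)=CCBr | starting material
5 | sodium (1Z)-1-[(4R)-4-benzyl-2-oxo-1,3-oxazolidin-3-yl]-3-methylbuta-1,3-dien-1-olate (sodium dienolate of 3) | C=C(C)/C=C(\[O-])N1C(=O)OC[C@H]1Cc1ccccc1.[Na+] | intermediate (not isolated)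
6 | (4R)-4-benzyl-3-[(2R)-5-methyl-2-(prop-1-en-2-yl)hex-4-enoyl]-1,3-oxazolidin-2-one | C=C(C)[C@@H](CC=C(C)C)C(=O)N1C(=O)OC[C@H]1Cc1ccccc1 | intermediate
7 | (R)-lavandulol, (2R)-5-methyl-2-(prop-1-en-2-yl)hex-4-en-1-ol | C=C(C)[C@@H](CC=C(C)C)CO | intermediate
8 | (R)-lavandulyl iodide, (3R)-3-(iodomethyl)-2,6-dimethylhepta-1,5-diene | C=C(C)[C@@H](CC=C(C)C)CI | intermediate
9 | 4-hydroxy-2-methoxybenzaldehyde | COc1cc(O)ccc1C=O | starting material
10 | 2-methoxy-4-[(triisopropylsilyl)oxy]benzaldehyde | COc1cc(O[Si](C(C)C)(C(C)C)C(C)C)ccc1C=O | intermediate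
11 | {2-methoxy-4-[(triisopropylsilyl)oxy]phenyl}methanol | COc1cc(O[Si](C(C)C)(C(C)C)C(C)C)ccc1CO | intermediate
12 | 1-(2,4,6-trihydroxyphenyl)ethan-1-one (phloroacetophenone) | CC(=O)c1c(O)cc(O)cc1O | starting material
13 | 1-{2,6-dihydroxy-4-[(triisopropylsilyl)oxy]phenyl}ethan-1-one | CC(=O)c1c(O)cc(O[Si](C(C)C)(C(C)C)C(C)C)cc1O | intermediate
14 | 1-[2-hydroxy-6-({2-methoxy-4-[(triisopropylsilyl)oxy]phenyl}methoxy)-4-[(triisopropylsilyl)oxy]phenyl]ethan-1-one | CC(=O)c1c(O)cc(O[Si](C(C)C)(C(C)C)C(C)C)cc1OCc1ccc(O[Si](C(C)C)(C(C)C)C(C)C)cc1OC | intermediate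
15 | 1-[2-hydroxy-3-iodo-6-({2-methoxy-4-[(triisopropylsilyl)oxy]phenyl}methoxy)-4-[(triisopropylsilyl)oxy]phenyl]ethan-1-one | CC(=O)c1c(O)c(I)c(O[Si](C(C)C)(C(C)C)C(C)C)cc1OCc1ccc(O[Si](C(C)C)(C(C)C)C(C)C)cc1OC | intermediate
16 | 1-{2-[(tert-butyldimethylsilyl)oxy]-3-iodo-6-({2-methoxy-4-[(triisopropylsilyl)oxy]phenyl}methoxy)-4-[(triisopropylsilyl)oxy]phenyl}ethan-1-one | CC(=O)c1c(O[Si](C)(C)C(C)(C)C)c(I)c(O[Si](C(C)C)(C(C)C)C(C)C)cc1OCc1ccc(O[Si](C(C)C)(C(C)C)C(C)C)cc1OC | intermediate
17 | (R)-lavandulyllithium, [(2R)-5-methyl-2-(prop-1-en-2-yl)hex-4-en-1-yl]lithium | C=C(C)[C@@H](CC=C(C)C)C[Li] | intermediate (not isolated)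
18 | (R)-lavandulylzinc chloride, chlorido[(2R)-5-methyl-2-(prop-1-en-2-yl)hex-4-en-1-yl]zinc | C=C(C)[C@@H](CC=C(C)C)C[Zn]Cl | intermediate (not isolated)
19 | 1-{2-[(tert-butyldimethylsilyl)oxy]-6-({2-methoxy-4-[(triisopropylsilyl)oxy]phenyl}methoxy)-3-[(2S)-5-methyl-2-(prop-1-en-2-yl)hex-4-en-1-yl]-4-[(triisopropylsilyl)oxy]phenyl}ethan-1-one | C=C(C)[C@@H](CC=C(C)C)Cc1c(O[Si](C)(C)C(C)(C)C)c(C(C)=O)c(OCc2ccc(O[Si](C(C)C)(C(C)C)C(C)C)cc2OC)cc1O[Si](C(C)C)(C(C)C)C(C)C | intermediate
20 | 4,4,4-trifluoro-1-{2-[(tert-butyldimethylsilyl)oxy]-6-({2-methoxy-4-[(triisopropylsilyl)oxy]phenyl}methoxy)-3-[(2S)-5-methyl-2-(prop-1-en-2-yl)hex-4-en-1-yl]-4-[(triisopropylsilyl)oxy]phenyl}butane-1,3-dione | C=C(C)[C@@H](CC=C(C)C)Cc1c(O[Si](C)(C)C(C)(C)C)c(C(=O)CC(=O)C(F)(F)F)c(OCc2ccc(O[Si](C(C)C)(C(C)C)C(C)C)cc2OC)cc1O[Si](C(C)C)(C(C)C)C(C)C | intermediate (not isolated)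
21 | 2-diazo-1-{2-[(tert-butyldimethylsilyl)oxy]-6-({2-methoxy-4-[(triisopropylsilyl)oxy]phenyl}methoxy)-3-[(2S)-5-methyl-2-(prop-1-en-2-yl)hex-4-en-1-yl]-4-[(triisopropylsilyl)oxy]phenyl}ethan-1-one | C=C(C)[C@@H](CC=C(C)C)Cc1c(O[Si](C)(C)C(C)(C)C)c(C(=O)C=[N+]=[N-])c(OCc2ccc(O[Si](C(C)C)(C(C)C)C(C)C)cc2OC)cc1O[Si](C(C)C)(C(C)C)C(C)C | intermediate
22 | (2S)-5-[(tert-butyldimethylsilyl)oxy]-2-{2-methoxy-4-[(triisopropylsilyl)oxy]phenyl}-6-[(2S)-5-methyl-2-(prop-1-en-2-yl)hex-4-en-1-yl]-7-[(triisopropylsilyl)oxy]-2,3-dihydro-4H-chromen-4-one | C=C(C)[C@@H](CC=C(C)C)Cc1c(O[Si](C(C)C)(C(C)C)C(C)C)cc2c(c1O[Si](C)(C)C(C)(C)C)C(=O)C[C@@H](c1ccc(O[Si](C(C)C)(C(C)C)C(C)C)cc1OC)O2 | intermediate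
23 | (2S)-5,7-dihydroxy-2-(4-hydroxy-2-methoxyphenyl)-6-[(2S)-5-methyl-2-(prop-1-en-2-yl)hex-4-en-1-yl]-2,3-dihydro-4H-chromen-4-one | C=C(C)[C@@H](CC=C(C)C)Cc1c(O)cc2c(c1O)C(=O)C[C@@H](c1ccc(O)cc1OC)O2 | target

Total step count: 14.
Longest linear sequence: 9 steps (steps 5 and 6, then steps 8 to 14, from 4-hydroxy-2-methoxybenzaldehyde 9). The phloroacetophenone branch (steps 7 to 14 from 12) and the lavandulyl branch (steps 1 to 4 and 11 to 14) each run to 8 steps.

Steps most likely to fail

1. Step 13 (carbenoid C–H insertion). The carbenoid may be diverted into oxonium ylide formation at O1 followed by [1,2]-migration of the electron-rich benzyl group, or the catalyst may discriminate the two diastereotopic C2–H bonds poorly. The fallback sets out from 19 and comes back at 22, and closes the same C2–C3 bond without a carbenoid. Ketone 19 is O-acetylated through its potassium enolate (KN(SiMe3)2, Ac2O, THF, −78 °C) to the enol acetate 1-{2-[(tert-butyldimethylsilyl)oxy]-6-({2-methoxy-4-[(triisopropylsilyl)oxy]phenyl}methoxy)-3-[(2S)-5-methyl-2-(prop-1-en-2-yl)hex-4-en-1-yl]-4-[(triisopropylsilyl)oxy]phenyl}ethenyl acetate F1. DDQ (2,6-dichloropyridine, LiClO4, 4 Å sieves, 1,2-dichloroethane, rt) should then oxidize the benzylic ether C–H bond of the electron-rich ring B to an aryl-stabilized oxocarbenium ion, which the enol acetate captures at C3 (oxidative C–H cleavage with Mukaiyama-type closure, known for electron-rich benzylic ethers with tethered enol acetates). This closure is not stereocontrolled, so 22 is expected together with its C2 epimer, the (2R)-configured silyl-protected flavanone F2. The two are diastereomers and would be separated by preparative HPLC before step 14.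

2. Step 11 (Negishi coupling). Oxidative addition and transmetalation at the iodide flanked by two silyloxy groups may be so slow that β-hydride elimination of the alkylpalladium intermediate and protodezincation outrun the coupling. The fallback sets out from 15 and 17 and comes back at 19, with a boron nucleophile and the less hindered, unsilylated iodide. Lavandulyllithium 17 is trapped with B-methoxy-9-BBN (Et2O–THF, −78 °C → rt) to give lithium B-methoxy-B-[(2R)-5-methyl-2-(prop-1-en-2-yl)hex-4-en-1-yl]-9-borabicyclo[3.3.1]nonan-9-uide F3. B-alkyl Suzuki–Miyaura coupling of F3 with iodophenol 15 [PdCl2(dppf), K3PO4, DMF–H2O, rt → 45 °C] should give 1-{2-hydroxy-6-({2-methoxy-4-[(triisopropylsilyl)oxy]phenyl}methoxy)-3-[(2S)-5-methyl-2-(prop-1-en-2-yl)hex-4-en-1-yl]-4-[(triisopropylsilyl)oxy]phenyl}ethan-1-one F4. Silylation of F4 (t-BuMe2SiCl, imidazole, DMAP, DMF) then delivers 19.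

3. Step 12 (diazo transfer through the lithium enolate). The tert-butyldimethylsilyl group may migrate from the ortho phenolic oxygen to the enolate oxygen, or the para-silyloxy ketone may be attacked during enolate generation, before trifluoroacetylation is complete. The fallback sets out from 19 and comes back at 21 without any enolate. Condensation of 19 with N,N-dimethylformamide dimethyl acetal (neat, 90 °C) should give the enaminone (2E)-3-(dimethylamino)-1-{2-[(tert-butyldimethylsilyl)oxy]-6-({2-methoxy-4-[(triisopropylsilyl)oxy]phenyl}methoxy)-3-[(2S)-5-methyl-2-(prop-1-en-2-yl)hex-4-en-1-yl]-4-[(triisopropylsilyl)oxy]phenyl}prop-2-en-1-one F5. Diazo transfer from MeSO2N3 to F5 (MeCN, rt; triazoline formation and cycloreversion, a known route from enaminones to diazomethyl ketones) then gives 21.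

Further compounds

F1 | step 13 | 1-{2-[(tert-butyldimethylsilyl)oxy]-6-({2-methoxy-4-[(triisopropylsilyl)oxy]phenyl}methoxy)-3-[(2S)-5-methyl-2-(prop-1-en-2-yl)hex-4-en-1-yl]-4-[(triisopropylsilyl)oxy]phenyl}ethenyl acetate | C=C(C)[C@@H](CC=C(C)C)Cc1c(O[Si](C)(C)C(C)(C)C)c(C(=C)OC(C)=O)c(OCc2ccc(O[Si](C(C)C)(C(C)C)C(C)C)cc2OC)cc1O[Si](C(C)C)(C(C)C)C(C)C
F2 | step 13 | (2R)-5-[(tert-butyldimethylsilyl)oxy]-2-{2-methoxy-4-[(triisopropylsilyl)oxy]phenyl}-6-[(2S)-5-methyl-2-(prop-1-en-2-yl)hex-4-en-1-yl]-7-[(triisopropylsilyl)oxy]-2,3-dihydro-4H-chromen-4-one | C=C(C)[C@@H](CC=C(C)C)Cc1c(O[Si](C(C)C)(C(C)C)C(C)C)cc2c(c1O[Si](C)(C)C(C)(C)C)C(=O)C[C@H](c1ccc(O[Si](C(C)C)(C(C)C)C(C)C)cc1OC)O2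
F3 | step 11 | lithium B-methoxy-B-[(2R)-5-methyl-2-(prop-1-en-2-yl)hex-4-en-1-yl]-9-borabicyclo[3.3.1]nonan-9-uide | C=C(C)[C@@H](CC=C(C)C)C[B-]1(OC)C2CCCC1CCC2.[Li+]
F4 | step 11 | 1-{2-hydroxy-6-({2-methoxy-4-[(triisopropylsilyl)oxy]phenyl}methoxy)-3-[(2S)-5-methyl-2-(prop-1-en-2-yl)hex-4-en-1-yl]-4-[(triisopropylsilyl)oxy]phenyl}ethan-1-one | C=C(C)[C@@H](CC=C(C)C)Cc1c(O)c(C(C)=O)c(OCc2ccc(O[Si](C(C)C)(C(C)C)C(C)C)cc2OC)cc1O[Si](C(C)C)(C(C)C)C(C)C
F5 | step 12 | (2E)-3-(dimethylamino)-1-{2-[(tert-butyldimethylsilyl)oxy]-6-({2-methoxy-4-[(triisopropylsilyl)oxy]phenyl}methoxy)-3-[(2S)-5-methyl-2-(prop-1-en-2-yl)hex-4-en-1-yl]-4-[(triisopropylsilyl)oxy]phenyl}prop-2-en-1-one | C=C(C)[C@@H](CC=C(C)C)Cc1c(O[Si](C)(C)C(C)(C)C)c(C(=O)/C=C/N(C)C)c(OCc2ccc(O[Si](C(C)C)(C(C)C)C(C)C)cc2OC)cc1O[Si](C(C)C)(C(C)C)C(C)C
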